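**Plan**
Retrosynthesis: the palmitate C–O bond and a silyl ether on the ring B phenol are cut first. The C1' acyloxymethyl group is then traced back to a methyl ester, and ring A is opened at C4'–C5', C2'–C3' and C5'–C6'.
Enabling feature: in ring A the C5' hydroxyl and the C3' methoxyl are meta, and the aryloxy carbon C6' lies between C5' and the carbon-bearing C1'. This is the pattern left by a vinylketene (C5', C2', C1', C6') joined to methoxyacetylene (C4', C3').
Forward: ring B is bought intact and monosilylated, and its free phenol displaces chloride from a chloromethylidene tert-butyl methyl malonate, which forms the C6'–O bond. The tert-butyl ester is then converted through the acid chloride into the diazo ketone, and irradiation with methoxyacetylene builds ring A.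
End game: hindrance-controlled reduction of the ring A ester, Mitsunobu esterification with palmitic acid, then desilylation.
Stereochemistry: the target has no stereocentre, and the alkene geometry of the open-chain precursors disappears when C6' becomes aromatic.

Key step: step 8

Assumption: all methoxy-, chloro- and aryloxymethylidene compounds are expected as E/Z mixtures. One isomer is drawn throughout, and both converge in the key step.
Abbreviation: Ar = 2-(methoxycarbonyl)-5-methyl-3-[(triisopropylsilyl)oxy]phenyl (ring B).

**Step 1**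
Reactants: 1 methyl 2,6-dihydroxy-4-methylbenzoate
Product: 2 methyl 2-hydroxy-4-methyl-6-[(triisopropylsilyl)oxy]benzoate
Conditions: TIPSCl (1.05 equiv), imidazole, DMF, 0 °C to rt
Reagents that add atoms: triisopropylsilyl chloride, CC(C)[Si](Cl)(C(C)C)C(C)C
Why: In this phenol silylation the second hydroxyl is locked in a hydrogen bond to the ester carbonyl once the first is silylated, so one equivalent should stop at the monoether; TIPS is chosen because it withstands K2CO3, TFA, oxalyl chloride, diazomethane, light and hydride and adds bulk next to the ring B ester.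

**Step 2**
Reactants: 3 tert-butyl methyl malonate
Product: 4 1-tert-butyl 3-methyl (2Z)-2-(methoxymethylidene)propanedioate
Conditions: HC(OMe)3, Ac2O, 110 °C, MeOAc distilled off
Reagents that add atoms: trimethyl orthoformate, COC(OC)OC
Why: This is the alkoxymethylenation of an active methylene compound with an orthoformate, driven by Ac2O trapping the methanol, and no Lewis acid is added so that the tert-butyl ester should survive.

**Step 3**
Reactants: 4 1-tert-butyl 3-methyl (2Z)-2-(methoxymethylidene)propanedioate
Product: 6 1-tert-butyl 3-methyl (2Z)-2-(chloromethylidene)propanedioate, via potassium enolate 5 (not isolated)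
Conditions: KOH (1.0 equiv), MeOH, 0 °C, evaporated to dryness; (COCl)2, DMF (cat.), CH2Cl2, 0 °C to rt
Reagents that add atoms: potassium hydroxide, [K+].[OH-] (O and K of 5); oxalyl chloride, O=C(Cl)C(=O)Cl (Cl of 6)
Why: Hydroxide attacks the vinylic carbon by addition–elimination and the resulting tricarbonyl enolate is converted into the vinylogous acid chloride by the Vilsmeier reagent without release of HCl; the chloride is needed because aryloxide leaves better than methoxide, so a direct exchange on 4 would run backwards.

**Step 4**
Reactants: 2 methyl 2-hydroxy-4-methyl-6-[(triisopropylsilyl)oxy]benzoate; 6 1-tert-butyl 3-methyl (2Z)-2-(chloromethylidene)propanedioate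
Product: 7 1-tert-butyl 3-methyl (2Z)-2-[(ArO)methylidene]propanedioate
Conditions: K2CO3, MeCN, 0 °C to rt
Reagents that add atoms: none
Why: In this nucleophilic vinylic substitution the phenoxide adds to the doubly activated carbon and chloride, the far better nucleofuge, leaves irreversibly, which sets the future C6'–O bond.

**Step 5**
Reactants: 7 1-tert-butyl 3-methyl (2Z)-2-[(ArO)methylidene]propanedioate
Product: 8 (2E)-3-(ArO)-2-(methoxycarbonyl)prop-2-enoic acid
Conditions: TFA, CH2Cl2, 0 °C to rt; toluene co-evaporation
Reagents that add atoms: none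
Why: Acidolysis of the tert-butyl ester (loss of isobutene) frees one carboxyl group without any nucleophile that could attack the vinylic carbon, which is why saponification is avoided, and the methyl esters, the aryl TIPS ether and the acceptor-substituted enol ether should be inert to anhydrous TFA.

**Step 6**
Reactants: 8 (2E)-3-(ArO)-2-(methoxycarbonyl)prop-2-enoic acid
Product: 10 methyl (2E)-4-diazo-2-[(ArO)methylidene]-3-oxobutanoate, via acid chloride 9 (not isolated)
Conditions: (COCl)2, DMF (cat.), CH2Cl2, 0 °C, evaporated; added to CH2N2 (2.3 equiv), Et2O, −15 to 0 °C; AcOH quench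
Reagents that add atoms: oxalyl chloride, O=C(Cl)C(=O)Cl (Cl of 9); diazomethane, C=[N+]=[N-] (CHN2 of 10)
Why: In this acylation of diazomethane (first stage of the Arndt–Eistert sequence) 9 has no α-hydrogen, acylation at −15 °C should outrun dipolar cycloaddition to a trisubstituted donor-capped alkene, and the second equivalent of diazomethane consumes the HCl, so only a small excess ever meets the alkene.

**Step 7**
Reactants: 11 chloroacetaldehyde dimethyl acetal
Product: 13 methoxyacetylene, via sodium methoxyacetylide 12 (not isolated)
Conditions: NaNH2 (3 equiv), NH3(l), −33 °C; NH3 evaporated; sat. aq. NaCl, −20 °C; distilled into a cold trap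
Reagents that add atoms: sodium amide, [Na+].[NH2-] (Na of 12)
Why: Twofold β-elimination (HCl, then MeOH) from the chloroacetal is the standard preparation of alkoxyacetylenes, and the third equivalent of base holds the product as its acetylide until the quench.

**Step 8**
Reactants: 10 methyl (2E)-4-diazo-2-[(ArO)methylidene]-3-oxobutanoate; 13 methoxyacetylene
Product: 18 methyl 3-hydroxy-5-methoxy-2-(ArO)benzoate, via vinylketene 14 (not isolated), via vinylcyclobutenone 15 (not isolated), via dienylketene 16 (not isolated), via cyclohexadienone 17 (not isolated)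
Conditions: 13 (4 equiv), ClCH2CH2Cl, hν (254 nm, low-pressure Hg lamps, Vycor), 5 °C; excess 13 vented; 80 °C
Reagents that add atoms: none
Why: Irradiation of 10 causes loss of N2 with a 1,2-shift of the alkenyl group (Wolff rearrangement) to vinylketene 14; the unsubstituted, nucleophilic alkyne carbon of 13 (future C4') then bonds to the ketene carbonyl carbon (C5') and the methoxy-bearing carbon (C3') bonds to the former diazo carbon (C2'), a polarity-matched [2+2] cycloaddition giving cyclobutenone 15. At 80 °C 15 opens conrotatorily (four electrons) to dienylketene 16, ring A closes by a disrotatory six-electron electrocyclization between C5' and C6', and dienone 17 enolizes to the phenol. This is the Danheiser benzannulation in its second-generation, photochemical diazo ketone form, for which alkoxyalkynes are established ketenophiles. Only regiocontrol is required: the ketene/ynol ether polarity places OMe meta to the new OH, and the connectivity of the cascade places OAr ortho to that OH with the ester on its other side. No stereocentre persists (C4 of 15 and C6 of 17 are transient and racemic) and the geometry of 10 is erased, the isomer with the aryloxy group pointing inward merely closing more slowly. The ring B ester and silyl ether are spectators, the ester on the vinylketene raises its electrophilicity toward the electron-rich alkyne, and the excess of 13 should keep the ketene from being captured by the product phenol.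

**Step 9**
Reactants: 18 methyl 3-hydroxy-5-methoxy-2-(ArO)benzoate
Product: 19 methyl 2-[2-hydroxy-6-(hydroxymethyl)-4-methoxyphenoxy]-4-methyl-6-[(triisopropylsilyl)oxy]benzoate
Conditions: i-Bu2AlH (3.3 equiv), CH2Cl2, −78 to −40 °C; aq. potassium sodium tartrate
Reagents that add atoms: none
Why: In this sterically controlled hydride reduction the ring A ester has one open ortho position, whereas the ring B ester is flanked by OTIPS and the aryloxy group and twisted out of conjugation, so at low temperature only the former should be reduced (one equivalent of hydride goes to the phenol).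

**Step 10**
Reactants: 19 methyl 2-[2-hydroxy-6-(hydroxymethyl)-4-methoxyphenoxy]-4-methyl-6-[(triisopropylsilyl)oxy]benzoate; 20 palmitic acid
Product: 21 methyl 2-{2-hydroxy-4-methoxy-6-[(palmitoyloxy)methyl]phenoxy}-4-methyl-6-[(triisopropylsilyl)oxy]benzoate
Conditions: PPh3, DIAD, THF, 0 °C to rt
Reagents that add atoms: none
Why: In the Mitsunobu esterification only the primary alcohol is activated as an oxyphosphonium ion and the carboxylic acid, far more acidic than the phenol, supplies the nucleophile, so the C5' phenol needs no protection, and its meta relation to the benzylic carbon excludes quinone methide formation.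

**Step 11**
Reactants: 21 methyl 2-{2-hydroxy-4-methoxy-6-[(palmitoyloxy)methyl]phenoxy}-4-methyl-6-[(triisopropylsilyl)oxy]benzoate
Product: 22 betaethrin E
Conditions: Bu4NF, AcOH, THF, 0 °C
Reagents that add atoms: none
Why: Fluoride-induced cleavage of an aryl silyl ether is fast at 0 °C, and the AcOH buffer protonates the phenoxide so that neither the palmitate nor the methyl ester should be attacked.

**Compound list**
1 | methyl 2,6-dihydroxy-4-methylbenzoate | COC(=O)c1c(O)cc(C)cc1O | starting material
2 | methyl 2-hydroxy-4-methyl-6-[(triisopropylsilyl)oxy]benzoate | COC(=O)c1c(O)cc(C)cc1O[Si](C(C)C)(C(C)C)C(C)C | intermediate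
3 | tert-butyl methyl malonate | COC(=O)CC(=O)OC(C)(C)C | starting material
4 | 1-tert-butyl 3-methyl (2Z)-2-(methoxymethylidene)propanedioate | COC(=O)/C(=C/OC)C(=O)OC(C)(C)C | intermediate
5 | potassium enolate of tert-butyl methyl formylmalonate | COC(=O)/C(=C/[O-])C(=O)OC(C)(C)C.[K+] | intermediate
6 | 1-tert-butyl 3-methyl (2Z)-2-(chloromethylidene)propanedioate | COC(=O)/C(=C/Cl)C(=O)OC(C)(C)C | intermediate
7 | 1-tert-butyl 3-methyl (2Z)-2-({2-(methoxycarbonyl)-5-methyl-3-[(triisopropylsilyl)oxy]phenoxy}methylidene)propanedioate | COC(=O)/C(=C/Oc1cc(C)cc(O[Si](C(C)C)(C(C)C)C(C)C)c1C(=O)OC)C(=O)OC(C)(C)C | intermediate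
8 | (2E)-2-(methoxycarbonyl)-3-{2-(methoxycarbonyl)-5-methyl-3-[(triisopropylsilyl)oxy]phenoxy}prop-2-enoic acid | COC(=O)/C(=C/Oc1cc(C)cc(O[Si](C(C)C)(C(C)C)C(C)C)c1C(=O)OC)C(=O)O | intermediate
9 | methyl (2Z)-2-(chlorocarbonyl)-3-{2-(methoxycarbonyl)-5-methyl-3-[(triisopropylsilyl)oxy]phenoxy}prop-2-enoate | COC(=O)/C(=C/Oc1cc(C)cc(O[Si](C(C)C)(C(C)C)C(C)C)c1C(=O)OC)C(=O)Cl | intermediate
10 | methyl (2E)-4-diazo-2-({2-(methoxycarbonyl)-5-methyl-3-[(triisopropylsilyl)oxy]phenoxy}methylidene)-3-oxobutanoate | COC(=O)/C(=C/Oc1cc(C)cc(O[Si](C(C)C)(C(C)C)C(C)C)c1C(=O)OC)C(=O)C=[N+]=[N-] | intermediate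
11 | chloroacetaldehyde dimethyl acetal (2-chloro-1,1-dimethoxyethane) | COC(CCl)OC | starting material
12 | sodium methoxyacetylide | [Na+].[C-]#COC | intermediate
13 | methoxyacetylene | COC#C | intermediate
14 | vinylketene, methyl (2E)-2-[(ArO)methylidene]-4-oxobut-3-enoate | COC(=O)/C(=C/Oc1cc(C)cc(O[Si](C(C)C)(C(C)C)C(C)C)c1C(=O)OC)C=C=O | intermediate
15 | vinylcyclobutenone, methyl (2E)-3-(ArO)-2-(2-methoxy-4-oxocyclobut-2-en-1-yl)prop-2-enoate, racemic | COC(=O)/C(=C/Oc1cc(C)cc(O[Si](C(C)C)(C(C)C)C(C)C)c1C(=O)OC)C2C(=O)C=C2OC | intermediate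
16 | dienylketene, methyl 2-[(ArO)methylidene]-4-methoxy-6-oxohexa-3,5-dienoate, ketenyl and alkenyl groups cis on the central C=C | O=C=C/C(OC)=C\C(C(=O)OC)=C/Oc1cc(C)cc(O[Si](C(C)C)(C(C)C)C(C)C)c1C(=O)OC | intermediate
17 | cyclohexadienone, methyl 6-(ArO)-3-methoxy-5-oxocyclohexa-1,3-diene-1-carboxylate, racemic | COC1=CC(=O)C(Oc2cc(C)cc(O[Si](C(C)C)(C(C)C)C(C)C)c2C(=O)OC)C(C(=O)OC)=C1 | intermediate
18 | methyl 3-hydroxy-5-methoxy-2-{2-(methoxycarbonyl)-5-methyl-3-[(triisopropylsilyl)oxy]phenoxy}benzoate | COC(=O)c1cc(OC)cc(O)c1Oc1cc(C)cc(O[Si](C(C)C)(C(C)C)C(C)C)c1C(=O)OC | intermediate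
19 | methyl 2-[2-hydroxy-6-(hydroxymethyl)-4-methoxyphenoxy]-4-methyl-6-[(triisopropylsilyl)oxy]benzoate | OCc1cc(OC)cc(O)c1Oc1cc(C)cc(O[Si](C(C)C)(C(C)C)C(C)C)c1C(=O)OC | intermediate
20 | palmitic acid | CCCCCCCCCCCCCCCC(=O)O | starting material
21 | methyl 2-{2-hydroxy-4-methoxy-6-[(palmitoyloxy)methyl]phenoxy}-4-methyl-6-[(triisopropylsilyl)oxy]benzoate | CCCCCCCCCCCCCCCC(=O)OCc1cc(OC)cc(O)c1Oc1cc(C)cc(O[Si](C(C)C)(C(C)C)C(C)C)c1C(=O)OC | intermediate
22 | betaethrin E, methyl 2-hydroxy-6-{2-hydroxy-4-methoxy-6-[(palmitoyloxy)methyl]phenoxy}-4-methylbenzoate | CCCCCCCCCCCCCCCC(=O)OCc1cc(OC)cc(O)c1Oc1cc(C)cc(O)c1C(=O)OC | target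

Total step count: 11.
Longest linear sequence: 9 steps (3, 4, 6, 7, 8, 10, 18, 19, 21, 22, that is steps 2, 3, 4, 5, 6, 8, 9, 10, 11).

**Steps most likely to fail**

Step 8. The arene and the push–pull alkene absorb at the irradiation wavelength. Nitrogen loss may therefore stall through inner filtering, the aryl ether may be photolysed on long exposure, and the volatile alkyne may be lost or polymerize before the ketene is trapped.
The fallback sets out from 10 and returns to the route at 14. It separates nitrogen loss from the annulation.
- 10 is rearranged in the dark with PhCO2Ag (cat.) and Et3N in aqueous THF (Arndt–Eistert homologation). Water captures the ketene to give (3E)-4-(ArO)-3-(methoxycarbonyl)but-3-enoic acid F1.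
- Oxalyl chloride converts this into methyl (2E)-2-(2-chloro-2-oxoethyl)-3-(ArO)prop-2-enoate F2.
- Slow addition of Et3N to F2 and 13 in toluene regenerates vinylketene 14 by dehydrochlorination. The sequence through 15, 16 and 17 to 18 then runs purely thermally.

Step 6. Two processes threaten this step. Diazomethane may add as a 1,3-dipole across the doubly activated C=C bond, and the acid chloride may acylate ring B intramolecularly.
The fallback sets out from 4 (with 2 as partner) and returns at 10. It moves the diazomethane acylation to the methoxymethylidene stage, where the stronger donor makes the alkene a poorer dipolarophile and no arene is within reach.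
- TFA converts 4 into (2E)-3-methoxy-2-(methoxycarbonyl)prop-2-enoic acid F3.
- Oxalyl chloride gives methyl (2Z)-2-(chlorocarbonyl)-3-methoxyprop-2-enoate F4.
- Diazomethane gives methyl (2E)-4-diazo-2-(methoxymethylidene)-3-oxobutanoate F5.
- KOH exchanges methoxide for oxide at the vinylic carbon to give the potassium enolate of methyl 4-diazo-2-formyl-3-oxobutanoate F6.
- p-Toluenesulfonyl chloride gives methyl (2E)-4-diazo-3-oxo-2-{[(4-methylbenzenesulfonyl)oxy]methylidene}butanoate F7. The base-stable diazo ketone should tolerate both of these operations.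
- Phenol 2 with K2CO3 in MeCN displaces the sulfonate to give 10.

Step 9. Discrimination between the two methyl esters may be lost, with partial reduction of the ring B ester once the temperature needed for full conversion is reached.
The fallback sets out from 18 and returns at 19. It replaces steric control of hydride delivery by a functional-group difference.
- Me3SnOH in ClCH2CH2Cl at 80 °C should hydrolyse only the ring A ester, because doubly ortho-substituted benzoates resist acyl-oxygen cleavage. This gives 3-hydroxy-5-methoxy-2-(ArO)benzoic acid F8.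
- BH3·SMe2 in THF then reduces the carboxylic acid but not the remaining ester, giving 19.

**Further compounds**
F1 | step 8 | (3E)-3-(methoxycarbonyl)-4-{2-(methoxycarbonyl)-5-methyl-3-[(triisopropylsilyl)oxy]phenoxy}but-3-enoic acid | COC(=O)/C(=C/Oc1cc(C)cc(O[Si](C(C)C)(C(C)C)C(C)C)c1C(=O)OC)CC(=O)O
F2 | step 8 | methyl (2E)-2-(2-chloro-2-oxoethyl)-3-{2-(methoxycarbonyl)-5-methyl-3-[(triisopropylsilyl)oxy]phenoxy}prop-2-enoate | COC(=O)/C(=C/Oc1cc(C)cc(O[Si](C(C)C)(C(C)C)C(C)C)c1C(=O)OC)CC(=O)Cl
F3 | step 6 | (2E)-3-methoxy-2-(methoxycarbonyl)prop-2-enoic acid | COC(=O)/C(=C/OC)C(=O)O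
F4 | step 6 | methyl (2Z)-2-(chlorocarbonyl)-3-methoxyprop-2-enoate | COC(=O)/C(=C/OC)C(=O)Cl
F5 | step 6 | methyl (2E)-4-diazo-2-(methoxymethylidene)-3-oxobutanoate | COC(=O)/C(=C/OC)C(=O)C=[N+]=[N-]
F6 | step 6 | potassium enolate of methyl 4-diazo-2-formyl-3-oxobutanoate | COC(=O)/C(=C/[O-])C(=O)C=[N+]=[N-].[K+]
F7 | step 6 | methyl (2E)-4-diazo-3-oxo-2-{[(4-methylbenzenesulfonyl)oxy]methylidene}butanoate | COC(=O)/C(=C/OS(=O)(=O)c1ccc(C)cc1)C(=O)C=[N+]=[N-]
F8 | step 9 | 3-hydroxy-5-methoxy-2-{2-(methoxycarbonyl)-5-methyl-3-[(triisopropylsilyl)oxy]phenoxy}benzoic acid | OC(=O)c1cc(OC)cc(O)c1Oc1cc(C)cc(O[Si](C(C)C)(C(C)C)C(C)C)c1C(=O)OC
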